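All runs are calculated on assumed constants, and the scatter is random.

The vessel is closed and isothermal, and whether target reaches its plateau in it is a matter of two times: the time you allow, and the settling half-time, in which target closes half its gap to its plateau.

| flask | solid substrate | protic impurity | temperature | remark | time |
|---|---|---|---|---|---|
| violet | 1 M | 0.010 M | 95 °C | run made earlier |  |
| ochre | 1 M | 0.040 M | 106 °C | run made earlier |  |
| amber | 2 M | 0.020 M | 95 °C | run made earlier |  |
| epsilon | 1.0 M | 0.0200 M | 110 °C |  | 3.0 min |
| zeta | 1.0 M | 0.0200 M | 90 °C |  | 3.0 min |

violet run (percent of the solid substrate charged)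

| time / min | target / % |
|---|---|
| 0.667 | 76 |
| 1.33 | 82 |
| 2.00 | 83 |
| 3.00 | 80 |
| 4.00 | 79 |

ochre run (percent of the solid substrate charged)

| time / s | target / % |
|---|---|
| 20.0 | 77 |
| 40.0 | 85 |
| 60.0 | 83 |
| 80.0 | 84 |
| 120 | 81 |

amber run (percent of the solid substrate charged)

| time / min | target / % |
|---|---|
| 0.333 | 37 |
| 0.833 | 76 |
| 2.00 | 80 |
| 3.00 | 82 |
| 4.00 | 78 |

(readings scatter by 2 percentage points)

* the flask with the highest amount of target, in percent of the solid substrate charged ("all alike" if they lie within 1.5 percentage points) (epsilon / zeta / all alike)
* final target, as a percentage of the solid substrate charged, in epsilon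
* final target, as a percentage of the solid substrate charged, in zeta

- as a solid, counted per litre of solution: solid substrate
- what was read earlier has a scatter of 2 percentage points, one standard deviation
- steps that have been proposed: starting material <-> target; target <-> isomer of the product; isomer of the product <-> starting material; starting material + protic impurity -> quenched substrate; solid substrate <-> starting material
- at the start none of the solid substrate is in solution
- what has only dissolved of solid substrate counts as not reacted

Violet levels at a reading of 81.0 % of the charge, and its first reading gives a settling half-time of 0.166 min. Ochre levels at 83.2 % and reads 0.0892 min, a factor of 1.86. Ochre also holds more protic impurity, but I put the whole factor on temperature and hold it constant per degree, which gives an estimate of 0.220 min for zeta, the colder flask. Zeta's asked time then holds 13.6 half-times; this ratio of asked time to settling half-time is the turnover count. So zeta, and the hotter epsilon at an estimated 0.0712 min, should both be under thermodynamic control, and plateau height counts.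

If the impurity costs its own amount of substrate, target reads 81.8 % of what remains in violet and 86.7 % in ochre. Carrying that line in temperature, I reckon 86.7 % for epsilon and 78.0 % for zeta, so epsilon stands higher.

The forecast says 82 % and 81 %, hence all alike, holding that “warmth seems to favour the target slightly”; I take the same direction but a steeper slope.

The simulation gives 86.6 % in epsilon and 78.3 % in zeta, so the answer is epsilon.

    starting material ⇌ target (K = 22.0, k = 0.170 /s, Ea = 99.0 kJ/mol, ΔH = 30.0 kJ/mol)
    target ⇌ isomer of the product (K = 0.0860, k = 0.110 /s, Ea = 108 kJ/mol, ΔH = −41.0 kJ/mol)
    isomer of the product ⇌ starting material (k = 0.0230 /s, Ea = 99.0 kJ/mol)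
    starting material + protic impurity → quenched substrate (k = 6.80 /M/s, Ea = 41.0 kJ/mol)
    solid substrate ⇌ starting material, rate k5*(cs5 - [starting material]) while solid is left; crystals form when [starting material] > cs5 (solubility = 0.850 M, k = 1.10 /s)
    (constants at 110 °C)

In zeta the asked time spans 29.7 relaxation half-lives of target and isomer of the product, by that step alone, and 3.55 of isomer of the product and starting material, by that step alone, and target stands at 78.3 % after 30.0 min. Carried the same way to the neighbour flask, zeta kept at 65 °C, the turnover count falls from 13.6 to 3.32, which reckons 90.0 % of the gap closed, yet that flask ends with target at 32.6 % and starting material at 51.5 %.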